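## Retrosynthetic overview

1. Target 20 ⇐ protected biflavanone 18: one BCl3 operation frees the two MOM-protected phenols and the chelated 5''-OMe.
2. 18 ⇐ bis-aldehyde 15: both rings C close in one carbene-catalysed cascade in which each formyl carbon reacts as an acyl anion. C4–C3 forms by hydroacylation of the alkyne (first ring C), then C4''–C3'' by intramolecular Stetter addition to the resulting enone (second ring C). The C3–C3'' bond is the former triple bond.
3. 15 ⇐ C2-symmetric (S,S)-ynediol 9 + phenols 12 and 13: two invertive Mitsunobu etherifications set C2 and C2''.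
4. 9 ⇐ ynedione 7 ⇐ diol 5 ⇐ 4-methoxybenzaldehyde 1 + acetylene 2; rings A and B are bought as arenes.

Assumption: numbers follow the forward route and are also used in the overview; unit 1 is the 5,7-dihydroxy half (C2, C3, C4), unit 2 the 5-hydroxy-7-methoxy half (C2'', C3'', C4''); reagent- or catalyst-bound forms (oxyphosphonium ions, Breslow intermediates, borinate and borate esters) are not numbered apart from the compounds they carry, and in the fallbacks a reaction run at two like sites is labelled by its doubly reacted product.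

## Route

Step 1
Reactants: 1 4-methoxybenzaldehyde (2 equiv); 2 acetylene (1 equiv)
Product: 5 1,4-bis(4-methoxyphenyl)but-2-yne-1,4-diol (racemic and meso forms together), via BrMgC≡CMgBr 3 (not isolated), via bromomagnesium mono-adduct 4 (not isolated)
Conditions: EtMgBr (2 equiv), THF, 40 °C; then 1, 0 °C → rt; aq NH4Cl
Reagents that add atoms: none
Why: Double Grignard 1,2-addition of the acetylene bis(magnesium bromide) to the aldehyde is the classical entry to 1,4-diaryl-but-2-yne-1,4-diols, and no stereocontrol is needed because both carbinols are oxidised in step 2.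

Step 2
Reactants: 5 1,4-bis(4-methoxyphenyl)but-2-yne-1,4-diol
Product: 7 1,4-bis(4-methoxyphenyl)but-2-yne-1,4-dione, via racemic hydroxy ynone 6 (not isolated)
Conditions: activated MnO2 (20 equiv), CH2Cl2, rt
Reagents that add atoms: none
Why: MnO2 oxidation of benzylic-propargylic alcohols is selective and non-acidic, so the ynedione forms without Meyer–Schuster rearrangement and the stereorandom carbinols are erased.

Step 3
Reactants: 7 1,4-bis(4-methoxyphenyl)but-2-yne-1,4-dione
Product: 9 (1S,4S)-1,4-bis(4-methoxyphenyl)but-2-yne-1,4-diol, via (4S)-hydroxy ynone 8 (not isolated)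
Conditions: (S)-Alpine-Borane [B-isopinocampheyl-9-BBN from (−)-α-pinene] (2.5 equiv), THF then neat, rt, 48 h; ethanolamine work-up; recrystallise
Reagents that add atoms: none
Why: Midland reduction transfers the pinanyl β-hydrogen in a boat-like six-membered transition state with the slim alkynyl group next to the pinane methyl and the aryl group away from it, so the reagent from (−)-α-pinene should give the (S)-carbinol at each ketone; any wrong-face event becomes the separable meso diol, so the C2-symmetric diol is obtained in amplified ee.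

Step 4
Reactants: 10 2,4,6-trihydroxybenzaldehyde
Product: 12 2-hydroxy-4,6-bis(methoxymethoxy)benzaldehyde, via 4-O-MOM aldehyde 11 (not isolated)
Conditions: MOMCl (2.1 equiv), iPr2NEt (2.5 equiv), CH2Cl2, 0 °C → rt
Reagents that add atoms: chloromethyl methyl ether (MOMCl), COCCl
Why: Base-mediated O-alkylation (acetal formation) takes the free 4-OH and one ortho OH, while the last ortho OH is locked in the hydrogen bond to the formyl group and stays free for step 5.

Step 5
Reactants: 9 (1S,4S)-1,4-bis(4-methoxyphenyl)but-2-yne-1,4-diol; 12 2-hydroxy-4,6-bis(methoxymethoxy)benzaldehyde; 13 2-hydroxy-4,6-dimethoxybenzaldehyde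
Product: 15 2-{[(1R,4R)-4-(2-formyl-3,5-dimethoxyphenoxy)-1,4-bis(4-methoxyphenyl)but-2-yn-1-yl]oxy}-4,6-bis(methoxymethoxy)benzaldehyde, via mono-ether 14 (not isolated)
Conditions: 12 (1.0 equiv), PPh3, DIAD (1.1 equiv each), toluene, −20 °C; then 13 (1.3 equiv), PPh3, DIAD (1.4 equiv each), −20 → 0 °C
Reagents that add atoms: none
Why: Mitsunobu etherification with the acidic chelated phenols goes by SN2 inversion at each carbinol [(S,S) → (R,R)], elimination is impossible because the carbinol carbons have no β-hydrogen, a stereochemical leak gives the separable (R,S)-diastereomer and not the enantiomer, and the unsymmetrical product is statistical (about half at best, the two symmetrical bis-ethers being removed on silica).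

Step 6
Reactants: 15 the (1R,4R)-bis-aldehyde bis-ether
Product: 18 (2S,3R,2''S,3''R)-5,7-bis(methoxymethoxy)-5'',7'',4',4'''-tetramethoxy-3,3''-biflavanone, via ylidene flavanone 16 (not isolated), via regioisomeric ylidene flavanone 17 (not isolated)
Conditions: 3-mesityl-5,6,7,8-tetrahydro-4H-cyclohepta[d]thiazol-3-ium perchlorate (20 mol%), K2CO3 (40 mol%), THF (0.02 M), 70 °C
Reagents that add atoms: none
Why: Proposed new method: the thiazolylidene turns either aldehyde into its Breslow intermediate (acyl anion equivalent), which adds across the tethered unactivated alkyne in a concerted syn 6-exo-dig hydroacylation to close the first ring C as an (E)-3-ylidene chromanone (16 or 17, both converging), whose enone β-carbon is then attacked 6-exo-trig by the Breslow intermediate of the second aldehyde (intramolecular Stetter reaction) to close the second ring C; C2 and C2'' come unchanged from 15, the Stetter addition occurs anti to the neighbouring aryl group, and C3 and C3'' (each α to a ketone) settle under the carbonate to the diequatorial 2,3-trans and 2'',3''-trans arrangement, which with (2S,2''S) is (2S,3R,2''S,3''R); the closest known reaction type is the carbene-catalysed alkyne hydroacylation/intermolecular Stetter cascade of 2-(propargyloxy)benzaldehydes together with the intramolecular Stetter synthesis of chroman-4-ones.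

Step 7
Reactants: 18 the protected biflavanone
Product: 20 Ruixianglangdusu B, (2S,3R,2''S,3''R)-5,7,5''-trihydroxy-7'',4',4'''-trimethoxy-3,3''-biflavanone, via de-MOM biflavanone 19 (not isolated)
Conditions: BCl3 (8 equiv), CH2Cl2, −78 → 0 °C; then H2O
Reagents that add atoms: none
Why: Lewis-acid ether cleavage with BCl3 removes both MOM acetals at −78 °C and, through the six-membered chelate to the C4'' carbonyl, only the peri 5''-methyl ether on warming, leaving the non-chelated 7''- and 4'-methyl ethers and, in the absence of base, all four stereocentres untouched.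

## Compound list

1 | 4-methoxybenzaldehyde | COc1ccc(C=O)cc1 | starting material
2 | acetylene | C#C | starting material
3 | ethyne-1,2-diylbis(magnesium bromide), BrMgC≡CMgBr | Br[Mg]C#C[Mg]Br | intermediate
4 | racemic mono-adduct BrMgC≡C–CH(OMgBr)(C6H4-4-OMe) | COc1ccc(C(O[Mg]Br)C#C[Mg]Br)cc1 | intermediate
5 | 1,4-bis(4-methoxyphenyl)but-2-yne-1,4-diol (racemic + meso) | COc1ccc(C(O)C#CC(O)c2ccc(OC)cc2)cc1 | intermediate
6 | racemic 4-hydroxy-1,4-bis(4-methoxyphenyl)but-2-yn-1-one | COc1ccc(C(O)C#CC(=O)c2ccc(OC)cc2)cc1 | intermediate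
7 | 1,4-bis(4-methoxyphenyl)but-2-yne-1,4-dione | COc1ccc(C(=O)C#CC(=O)c2ccc(OC)cc2)cc1 | intermediate
8 | (4S)-4-hydroxy-1,4-bis(4-methoxyphenyl)but-2-yn-1-one (as its borinate in the flask) | COc1ccc([C@H](O)C#CC(=O)c2ccc(OC)cc2)cc1 | intermediate
9 | (1S,4S)-1,4-bis(4-methoxyphenyl)but-2-yne-1,4-diol | COc1ccc([C@H](O)C#C[C@@H](O)c2ccc(OC)cc2)cc1 | intermediate
10 | 2,4,6-trihydroxybenzaldehyde | O=Cc1c(O)cc(O)cc1O | starting material
11 | 2,6-dihydroxy-4-(methoxymethoxy)benzaldehyde | COCOc1cc(O)c(C=O)c(O)c1 | intermediate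
12 | 2-hydroxy-4,6-bis(methoxymethoxy)benzaldehyde | COCOc1cc(O)c(C=O)c(OCOC)c1 | intermediate
13 | 2-hydroxy-4,6-dimethoxybenzaldehyde | COc1cc(O)c(C=O)c(OC)c1 | starting material
14 | 2-{[(1R,4S)-4-hydroxy-1,4-bis(4-methoxyphenyl)but-2-yn-1-yl]oxy}-4,6-bis(methoxymethoxy)benzaldehyde | COc1ccc([C@@H](Oc2cc(OCOC)cc(OCOC)c2C=O)C#C[C@@H](O)c2ccc(OC)cc2)cc1 | intermediate
15 | 2-{[(1R,4R)-4-(2-formyl-3,5-dimethoxyphenoxy)-1,4-bis(4-methoxyphenyl)but-2-yn-1-yl]oxy}-4,6-bis(methoxymethoxy)benzaldehyde | COc1ccc([C@@H](Oc2cc(OCOC)cc(OCOC)c2C=O)C#C[C@H](Oc2cc(OC)cc(OC)c2C=O)c2ccc(OC)cc2)cc1 | intermediate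
16 | (2R,3E)-3-[(2S)-2-(2-formyl-3,5-dimethoxyphenoxy)-2-(4-methoxyphenyl)ethylidene]-2-(4-methoxyphenyl)-5,7-bis(methoxymethoxy)chroman-4-one | COc1ccc([C@H]2Oc3cc(OCOC)cc(OCOC)c3C(=O)/C2=C/[C@H](Oc2cc(OC)cc(OC)c2C=O)c2ccc(OC)cc2)cc1 | intermediate
17 | (2R,3E)-3-{(2S)-2-[2-formyl-3,5-bis(methoxymethoxy)phenoxy]-2-(4-methoxyphenyl)ethylidene}-5,7-dimethoxy-2-(4-methoxyphenyl)chroman-4-one | COc1ccc([C@@H](Oc2cc(OCOC)cc(OCOC)c2C=O)/C=C2/C(=O)c3c(OC)cc(OC)cc3O[C@@H]2c2ccc(OC)cc2)cc1 | intermediate
18 | (2S,3R,2''S,3''R)-5,7-bis(methoxymethoxy)-5'',7'',4',4'''-tetramethoxy-3,3''-biflavanone | COc1ccc([C@H]2Oc3cc(OCOC)cc(OCOC)c3C(=O)[C@@H]2[C@H]2C(=O)c3c(OC)cc(OC)cc3O[C@@H]2c2ccc(OC)cc2)cc1 | intermediate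
19 | (2S,3R,2''S,3''R)-5,7-dihydroxy-5'',7'',4',4'''-tetramethoxy-3,3''-biflavanone (boron-bound in the flask) | COc1ccc([C@H]2Oc3cc(O)cc(O)c3C(=O)[C@@H]2[C@H]2C(=O)c3c(OC)cc(OC)cc3O[C@@H]2c2ccc(OC)cc2)cc1 | intermediate
20 | Ruixianglangdusu B, (2S,3R,2''S,3''R)-5,7,5''-trihydroxy-7'',4',4'''-trimethoxy-3,3''-biflavanone | COc1ccc([C@H]2Oc3cc(O)cc(O)c3C(=O)[C@@H]2[C@H]2C(=O)c3c(O)cc(OC)cc3O[C@@H]2c2ccc(OC)cc2)cc1 | target

## Step count and risks

Total steps: 7. Longest linear sequence: 6 (steps 1 → 2 → 3 → 5 → 6 → 7); step 4 is a one-step side branch.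

**Most likely to fail, first: step 6.** The 2,6-dioxygenated, electron-rich aldehydes may form Breslow intermediates slowly. The enones 16/17 can be drained by base through γ-deprotonation (flavone formation, or 1,4-loss of the aryloxide to a 3-styrylflavone). C2 can also be scrambled by retro-oxa-Michael opening. The fallback sets out from 15 and comes back at 18, replacing the carbene acyl anion by base-free acyl radicals. Pinnick oxidation (NaClO2, NaH2PO4, 2-methyl-2-butene, t-BuOH/H2O) of both formyl groups gives the diacid F1. (PhSe)2/PBu3 converts it into the bis(Se-phenyl selenoester) F2. Slow addition of Bu3SnH/AIBN in benzene at 80 °C then generates an aroyl radical that cyclises 6-exo-dig onto the alkyne. After hydrogen transfer this gives the ylidene flavanone selenoester F3 or its regioisomer F4 (E/Z mixtures, not isolated). The second aroyl radical adds 6-exo-trig to the enone β-carbon, and a short K2CO3 equilibration of C3/C3'' delivers 18.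

**Second: step 5.** The p-anisyl propargylic oxyphosphonium ion can ionise, giving loss of inversion, C-alkylation of the phloroglucinol-type phenols or SN2′ allenes, on top of the statistical ceiling. The fallback sets out from 7 (with 12 and 13) and comes back at 15. It forms the aryl–oxygen bond instead, so the carbinol C–O bond is never broken. (R)-Alpine-Borane reduction of 7 gives the (1R,4R)-diol F5. Deoxyfluorination of 12 and 13 (PhenoFluor, CsF, toluene, 110 °C) gives 2-fluoro-4,6-bis(methoxymethoxy)benzaldehyde F6 and 2-fluoro-4,6-dimethoxybenzaldehyde F7. The sodium alkoxide of F5 (NaH, THF/DMF, −20 °C) displaces the fluoride ortho to the formyl group by SNAr, first on F6 to give the (1R,4R)-mono-ether F8 and then on F7 to give 15, with retention at both stereocentres.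

**Third: step 3.** The p-anisyl ketone may be reduced slowly, so that achiral 9-BBN from dehydroboration erodes selectivity, and the ynedione may suffer conjugate reduction. The fallback sets out from 1 and comes back at 9, building each carbinol by catalytic asymmetric alkynylation instead of reduction. Me2Zn/ProPhenol-catalysed addition of trimethylsilylacetylene to 1 (ligand enantiomer chosen for the (S)-carbinol) gives (S)-1-(4-methoxyphenyl)-3-(trimethylsilyl)prop-2-yn-1-ol F9. K2CO3/MeOH gives (R)-1-(4-methoxyphenyl)prop-2-yn-1-ol F10 (same spatial arrangement; the descriptor changes with the priorities). A second ProPhenol/Me2Zn alkynylation of 1 with the zinc alkoxide-acetylide of F10 gives 9, the meso diol again being removed.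

## Further compounds

F1 | step 6 | 2-{[(1R,4R)-4-(2-carboxy-3,5-dimethoxyphenoxy)-1,4-bis(4-methoxyphenyl)but-2-yn-1-yl]oxy}-4,6-bis(methoxymethoxy)benzoic acid | COc1ccc([C@@H](Oc2cc(OCOC)cc(OCOC)c2C(=O)O)C#C[C@H](Oc2cc(OC)cc(OC)c2C(=O)O)c2ccc(OC)cc2)cc1
F2 | step 6 | bis(Se-phenyl) selenoester of F1 | COc1ccc([C@@H](Oc2cc(OCOC)cc(OCOC)c2C(=O)[Se]c2ccccc2)C#C[C@H](Oc2cc(OC)cc(OC)c2C(=O)[Se]c2ccccc2)c2ccc(OC)cc2)cc1
F3 | step 6 | ylidene flavanone selenoester (ring C of unit 1 closed, Se-phenyl selenoester on ring A of unit 2, E/Z mixture) | COc1ccc([C@H]2Oc3cc(OCOC)cc(OCOC)c3C(=O)C2=C[C@H](Oc2cc(OC)cc(OC)c2C(=O)[Se]c2ccccc2)c2ccc(OC)cc2)cc1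
F4 | step 6 | regioisomeric ylidene flavanone selenoester (ring C of unit 2 closed, Se-phenyl selenoester on ring A of unit 1, E/Z mixture) | COc1ccc([C@@H](Oc2cc(OCOC)cc(OCOC)c2C(=O)[Se]c2ccccc2)C=C2C(=O)c3c(OC)cc(OC)cc3O[C@@H]2c2ccc(OC)cc2)cc1
F5 | step 5 | (1R,4R)-1,4-bis(4-methoxyphenyl)but-2-yne-1,4-diol | COc1ccc([C@@H](O)C#C[C@H](O)c2ccc(OC)cc2)cc1
F6 | step 5 | 2-fluoro-4,6-bis(methoxymethoxy)benzaldehyde | COCOc1cc(F)c(C=O)c(OCOC)c1
F7 | step 5 | 2-fluoro-4,6-dimethoxybenzaldehyde | COc1cc(F)c(C=O)c(OC)c1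
F8 | step 5 | 2-{[(1R,4R)-4-hydroxy-1,4-bis(4-methoxyphenyl)but-2-yn-1-yl]oxy}-4,6-bis(methoxymethoxy)benzaldehyde | COc1ccc([C@@H](Oc2cc(OCOC)cc(OCOC)c2C=O)C#C[C@H](O)c2ccc(OC)cc2)cc1
F9 | step 3 | (S)-1-(4-methoxyphenyl)-3-(trimethylsilyl)prop-2-yn-1-ol | COc1ccc([C@H](O)C#C[Si](C)(C)C)cc1
F10 | step 3 | (R)-1-(4-methoxyphenyl)prop-2-yn-1-ol | COc1ccc([C@H](O)C#C)cc1
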